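**Strategy.** The oxepane is not closed directly; everything rests on disconnecting the C-6–C-11 bond (numbering below). Dichloroketene adds to the C-6=C-7 cycloheptene, and the C-15 hydroxyl caps the resulting endo-α-chlorocyclobutanone as a six-membered hemiketal (O, C-13, C-6, C-5, C-4, C-15), the precursor. Base then triggers a semibenzilic (quasi-Favorskii) shift of C-6 from C-13 to C-11: in one operation the cyclobutane contracts to the C-6/C-7/C-11 cyclopropane and the hemiketal ring grows by C-11 into the seven-membered lactone, later reduced to the ether. The step exploits the cyclopropylcarbinyl C-11–C-13–O motif shared by cyclopropane and oxepane. An Ireland–Claisen rearrangement and ring-closing metathesis build the carbocycle.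

Key step: step 16

Remark (numbering): aromadendrane numbering of the target is used throughout: C-1 and C-5 are the ring-fusion CH groups, C-2 the acetal carbon, C-3=C-4 the enol ether, C-6/C-7/C-11 the cyclopropane, C-8 and C-9 the ring CH2 groups, C-10 the carbinol carbon, C-12 the acetoxymethyl carbon, C-13 and C-15 the oxepane CH2 groups on C-11 and C-4.

Remark (stereochemistry): C-4 is carried as a mixture of epimers from step 10 to step 22 and the lactol carbons of 27 and 32 as anomeric mixtures; these centres are left undefined in the SMILES and are removed or fixed in steps 19 and 23.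

**Step 1**
Reactants: 1 geraniol
Product: 2 (2S,3S)-2,3-epoxygeraniol
Conditions: Ti(OiPr)4 (cat.), L-(+)-diethyl tartrate (cat.), t-BuOOH, 4 Å molecular sieves, CH2Cl2, −20 °C
Reagents that add atoms: tert-butyl hydroperoxide CC(C)(C)OO
Why: Sharpless asymmetric epoxidation of the allylic alcohol; with L-(+)-diethyl tartrate the oxygen is delivered to the alkene face that gives the (2S,3S)-epoxide, which fixes the later C-10 stereocentre.

**Step 2**
Reactants: 2 (2S,3S)-2,3-epoxygeraniol
Product: 3 (S)-3,7-dimethyloct-6-ene-1,3-diol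
Conditions: NaAlH2(OCH2CH2OMe)2, THF, 0 °C
Reagents that add atoms: none
Why: The alkoxy-aluminate formed at the primary hydroxyl delivers hydride intramolecularly to C-2 of the 2,3-epoxy alcohol (reductive epoxide opening), so the 1,3-diol forms with the tertiary C–O bond and its configuration untouched.

**Step 3**
Reactants: 3 (S)-3,7-dimethyloct-6-ene-1,3-diol
Product: 5 (S)-3-hydroxy-3,7-dimethyloct-6-enoic acid, via aldehyde 4 (not isolated)
Conditions: TEMPO (cat.), PhI(OAc)2, MeCN–H2O, rt
Reagents that add atoms: water O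
Why: Nitroxyl-catalysed oxidation with PhI(OAc)2 in wet acetonitrile takes only the primary alcohol through aldehyde 4 and its hydrate to the acid, leaving the tertiary hydroxyl and the trisubstituted alkene alone.

**Step 4**
Reactants: 5 (S)-3-hydroxy-3,7-dimethyloct-6-enoic acid
Product: 7 (S)-3,7-dimethyl-3-(triethylsilyloxy)oct-6-enoic acid, via silyl ester 6 (not isolated)
Conditions: Et3SiOTf, 2,6-lutidine, CH2Cl2, −78 to 0 °C; then K2CO3, MeOH, 0 °C
Reagents that add atoms: triethylsilyl trifluoromethanesulfonate CC[Si](CC)(CC)OS(=O)(=O)C(F)(F)F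
Why: The silyl triflate silylates the hindered tertiary alcohol and the acid, and mild methanolysis then cleaves only the labile silyl ester (protecting-group step; C-10 is not touched).

**Step 5**
Reactants: 8 2-bromoprop-2-en-1-ol
Product: 9 2-bromoprop-2-en-1-yl 4-methoxybenzyl ether
Conditions: NaH, 4-methoxybenzyl chloride, Bu4NI (cat.), THF–DMF, 0 °C to rt
Reagents that add atoms: 4-methoxybenzyl chloride COc1ccc(CCl)cc1
Why: Williamson etherification of the primary alkoxide with the benzylic chloride masks the future C-15 oxygen as an oxidatively removable ether.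

**Step 6**
Reactants: 9 2-bromoprop-2-en-1-yl 4-methoxybenzyl ether; 10 (R)-but-3-yn-2-ol
Product: 11 (R)-5-[(4-methoxybenzyloxy)methyl]hex-5-en-3-yn-2-ol
Conditions: PdCl2(PPh3)2 (cat.), CuI (cat.), Et3N, THF, rt
Reagents that add atoms: none
Why: Sonogashira coupling of the vinyl bromide with the terminal alkyne joins C-4 to C-5 without touching the carbinol stereocentre.

**Step 7**
Reactants: 11 (R)-5-[(4-methoxybenzyloxy)methyl]hex-5-en-3-yn-2-ol
Product: 12 (2R,3Z)-5-[(4-methoxybenzyloxy)methyl]hexa-3,5-dien-2-ol
Conditions: H2 (1 atm), Pd/CaCO3 poisoned with Pb(OAc)2 (Lindlar catalyst), quinoline, EtOAc, rt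
Reagents that add atoms: none
Why: Syn addition of one equivalent of H2 on Pd/CaCO3–Pb(OAc)2 (Lindlar semihydrogenation) gives the cis-alkene, while the 1,1-disubstituted alkene and the benzylic ether are spared.

**Step 8**
Reactants: 7 (S)-3,7-dimethyl-3-(triethylsilyloxy)oct-6-enoic acid; 12 (2R,3Z)-dienol
Product: 13 (2R,3Z)-5-[(4-methoxybenzyloxy)methyl]hexa-3,5-dien-2-yl (S)-3,7-dimethyl-3-(triethylsilyloxy)oct-6-enoate
Conditions: EDC·HCl, DMAP, CH2Cl2, 0 °C to rt
Reagents that add atoms: none
Why: Carbodiimide/DMAP (Steglich) esterification acylates the secondary allylic alcohol with retention, since the C–O bond of the carbinol is not broken.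

**Step 9**
Reactants: 13 allylic ester
Product: 16 open-chain primary alcohol (C-1–C-5 bond formed), via ketene acetal 14 (not isolated), via silyl ester 15 (not isolated)
Conditions: LiN(iPr)2, Me3SiCl–Et3N, THF, −78 °C, then 55 °C; then LiAlH4, 0 °C
Reagents that add atoms: none
Why: Ireland–Claisen rearrangement: kinetic enolisation in THF with in situ silylation gives ketene acetal 14 with the C-10 carbon cis to the allylic oxygen, and the chair [3,3] shift, in which the carbinol methyl must be equatorial because of allylic 1,3-strain with the cis-alkene, transfers the (R)-carbinol chirality to C-1 and C-5 (syn, the later cis ring fusion); LiAlH4 then reduces silyl ester 15 in the same flask.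

**Step 10**
Reactants: 16 open-chain primary alcohol
Product: 18 diol (new CH2OH = C-3), via bis-borane 17 (not isolated)
Conditions: 9-BBN, THF, 0 °C to rt; then NaOH, H2O2
Reagents that add atoms: hydrogen peroxide OO
Why: Hydroboration–oxidation: 9-BBN attacks the least hindered 1,1-disubstituted alkene with boron on the CH2 group much faster than the 1,2-disubstituted and trisubstituted alkenes, giving the primary alcohol; C-4 forms without control, which does not matter.

**Step 11**
Reactants: 18 diol
Product: 19 dibenzyl ether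
Conditions: NaH, BnBr, Bu4NI (cat.), THF–DMF, 0 °C to rt
Reagents that add atoms: benzyl bromide BrCc1ccccc1
Why: Williamson benzylation of both primary alkoxides.

**Step 12**
Reactants: 19 dibenzyl ether
Product: 20 cycloheptene (C-6=C-7)
Conditions: second-generation Grubbs catalyst RuCl2(=CHPh)(PCy3)(H2IMes) (cat.), CH2Cl2 (5 mM), 40 °C
Reagents that add atoms: none
Why: Ring-closing metathesis between the propenyl and prenyl termini closes the seven-membered carbocycle at C-6=C-7 and is driven by loss of volatile 2-methylbut-2-ene.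

**Step 13**
Reactants: 20 cycloheptene
Product: 21 cis-fused α,α-dichlorocyclobutanone (C=O on C-6, CCl2 on C-7)
Conditions: Cl3CCOCl, Zn–Cu couple, Et2O–DME, rt, ultrasound
Reagents that add atoms: trichloroacetyl chloride ClC(Cl)(Cl)C(Cl)=O
Why: Thermal [2+2] cycloaddition of dichloroketene (made in the flask) is suprafacial on the alkene and so gives a cis-fused cyclobutanone on the face opposite to the three substituents at C-1, C-5 and C-10; the carbonyl carbon is expected to bond to C-6 and the bulky CCl2 carbon to the less hindered C-7, and the regioisomer is carried along because it gives the same lactone in step 16.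

**Step 14**
Reactants: 21 α,α-dichlorocyclobutanone
Product: 22 endo-α-chlorocyclobutanone
Conditions: Bu3SnH (1 equiv), AIBN (cat.), cyclohexane, 80 °C
Reagents that add atoms: none
Why: Radical monodechlorination: the α-keto radical takes hydrogen from Bu3SnH on the open convex face, which leaves the remaining chlorine endo.

**Step 15**
Reactants: 22 endo-α-chlorocyclobutanone
Product: 24 six-membered hemiketal (lactol), via hydroxy ketone 23 (not isolated)
Conditions: DDQ, CH2Cl2–pH 7 buffer, 0 °C
Reagents that add atoms: none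
Why: DDQ removes the 4-methoxybenzyl group by benzylic oxidation under neutral conditions, and the freed C-15 hydroxyl of 23 adds to the strained, chlorine-activated cyclobutanone carbonyl to give the six-membered hemiketal, whose ring oxygen can only lie cis to C-5 on the four-membered ring.

**Step 16**
Reactants: 24 six-membered hemiketal
Product: 25 seven-membered lactone fused to the C-6/C-7/C-11 cyclopropane
Conditions: KN(SiMe3)2 (1.05 equiv), THF, −78 to 0 °C
Reagents that add atoms: none
Why: Deprotonation of the hemiketal hydroxyl gives an alkoxide that pushes the C-13–C-6 bond onto C-11 as the endo chloride leaves (semibenzilic, or quasi-Favorskii, rearrangement; the closest known reaction is the ring contraction of 2-chlorocyclobutanones by external alkoxide, here with the alkoxide tethered as a lactol). The 1,2-shift contracts the cyclobutane to the C-6/C-7/C-11 cyclopropane (mode: 3-exo-tet displacement at C-11 by the migrating C-6) and, because C-11 is thereby inserted between C-13 and C-6, turns the six-membered hemiketal ring (O, C-13, C-6, C-5, C-4, C-15) into the seven-membered lactone, which is not closed from an open chain but grows by one atom. C-11 is inverted, C-6 entering anti to chloride, so the endo chlorine set in step 14 puts the acyl carbon C-13 endo and hydrogen exo, while C-5, C-6 and C-7 keep their configuration. The step needs the migrating bond antiperiplanar to C–Cl, which the pseudo-equatorial endo chloride of the cis-fused four-membered ring provides, and it must outrun enolisation or haloform-type cleavage of the open hydroxy ketone, which the closed hemiketal form and a stoichiometric non-nucleophilic base at low temperature secure. The minor cycloadduct with the carbonyl on C-7 gives the same lactone through a seven-membered hemiketal.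

**Step 17**
Reactants: 25 lactone
Product: 26 11-(hydroxymethyl) lactone
Conditions: LiN(iPr)2, THF, −78 °C; then CH2O (gas), −78 to −40 °C
Reagents that add atoms: formaldehyde C=O
Why: Aldol addition of the lithium enolate of the cyclopropyl lactone to formaldehyde; because the lactone carbonyl is held endo by the ring, the hydroxymethyl group can only enter on the exo side, which sets the quaternary C-11.

**Step 18**
Reactants: 26 11-(hydroxymethyl) lactone
Product: 27 lactol
Conditions: iBu2AlH, CH2Cl2, −78 °C
Reagents that add atoms: none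
Why: iBu2AlH reduces the lactone to the lactol at low temperature, where the tetrahedral aluminium acetal does not collapse further.

**Step 19**
Reactants: 27 lactol
Product: 28 oxepane alcohol
Conditions: Et3SiH, BF3·OEt2, CH2Cl2, −78 °C
Reagents that add atoms: none
Why: Ionic hydrogenation: BF3 ionises the lactol to an oxocarbenium ion stabilised by the ring oxygen and the cyclopropane, and Et3SiH delivers hydride to C-13 without opening the ring.

**Step 20**
Reactants: 28 oxepane alcohol
Product: 29 C-12 acetate
Conditions: Ac2O, pyridine, DMAP (cat.), CH2Cl2, 0 °C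
Reagents that add atoms: acetic anhydride CC(=O)OC(C)=O
Why: Acylation of the only free hydroxyl.

**Step 21**
Reactants: 29 C-12 acetate
Product: 30 diol (C-2 and C-3 hydroxyls free)
Conditions: H2 (1 atm), Pd(OH)2/C, EtOAc, rt
Reagents that add atoms: none
Why: Hydrogenolysis of both benzyl ethers over Pd(OH)2/C; cyclopropane, acetate and the tertiary silyl ether are not affected.

**Step 22**
Reactants: 30 diol
Product: 31 dialdehyde
Conditions: Dess–Martin periodinane, NaHCO3, CH2Cl2, 0 °C to rt
Reagents that add atoms: none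
Why: Dess–Martin oxidation takes both primary alcohols to aldehydes under buffered conditions, with the tertiary oxygen still silylated so that it can neither add to the C-3 aldehyde nor be lost by β-elimination.

**Step 23**
Reactants: 31 dialdehyde
Product: 33 10-O-triethylsilyl ether of the target, via enol hemiacetal 32 (not isolated)
Conditions: Ac2O, Et3N, DMAP (cat.), CH2Cl2, 0 °C to rt
Reagents that add atoms: acetic anhydride CC(=O)OC(C)=O
Why: Amine base enolises the C-3 aldehyde toward C-4, the enol oxygen adds to the C-2 aldehyde to give 2-hydroxy-dihydropyran 32, and acylation traps it; the hemiacetal equilibrates before acylation, so the acetate should settle axial (anomeric effect) and trans to the bulky C-10 carbon on C-1, as in the target.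

**Step 24**
Reactants: 33 10-O-triethylsilyl ether of the target
Product: 34 target CNP0250836.3
Conditions: HF·pyridine, pyridine, THF, 0 °C to rt
Reagents that add atoms: none
Why: Fluoride cleaves the tertiary Si–O bond under pyridine-buffered conditions that should spare the enol acetal and both acetates.

**Compound list**

1 | geraniol, (2E)-3,7-dimethylocta-2,6-dien-1-ol | CC(C)=CCC/C(C)=C/CO | starting material
2 | (2S,3S)-2,3-epoxygeraniol | CC(C)=CCC[C@]1(C)O[C@H]1CO | intermediate
3 | (S)-3,7-dimethyloct-6-ene-1,3-diol | CC(C)=CCC[C@](C)(O)CCO | intermediate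
4 | (S)-3-hydroxy-3,7-dimethyloct-6-enal (not isolated) | CC(C)=CCC[C@](C)(O)CC=O | intermediate
5 | (S)-3-hydroxy-3,7-dimethyloct-6-enoic acid | CC(C)=CCC[C@](C)(O)CC(=O)O | intermediate
6 | triethylsilyl (S)-3,7-dimethyl-3-(triethylsilyloxy)oct-6-enoate (not isolated) | CC(C)=CCC[C@](C)(O[Si](CC)(CC)CC)CC(=O)O[Si](CC)(CC)CC | intermediate
7 | (S)-3,7-dimethyl-3-(triethylsilyloxy)oct-6-enoic acid | CC(C)=CCC[C@](C)(O[Si](CC)(CC)CC)CC(=O)O | intermediate
8 | 2-bromoprop-2-en-1-ol | OCC(Br)=C | starting material
9 | 2-bromoprop-2-en-1-yl 4-methoxybenzyl ether | COc1ccc(COCC(Br)=C)cc1 | intermediate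
10 | (R)-but-3-yn-2-ol | C[C@@H](O)C#C | starting material
11 | (R)-5-[(4-methoxybenzyloxy)methyl]hex-5-en-3-yn-2-ol | C[C@@H](O)C#CC(=C)COCc1ccc(OC)cc1 | intermediate
12 | (2R,3Z)-5-[(4-methoxybenzyloxy)methyl]hexa-3,5-dien-2-ol | C[C@@H](O)/C=C\C(=C)COCc1ccc(OC)cc1 | intermediate
13 | (2R,3Z)-5-[(4-methoxybenzyloxy)methyl]hexa-3,5-dien-2-yl (S)-3,7-dimethyl-3-(triethylsilyloxy)oct-6-enoate | CC(C)=CCC[C@](C)(O[Si](CC)(CC)CC)CC(=O)O[C@H](C)/C=C\C(=C)COCc1ccc(OC)cc1 | intermediate
14 | trimethylsilyl ketene acetal of 13, C-10 carbon cis to the allylic oxygen (not isolated) | CC(C)=CCC[C@](C)(O[Si](CC)(CC)CC)/C=C(/O[Si](C)(C)C)O[C@H](C)/C=C\C(=C)COCc1ccc(OC)cc1 | intermediate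
15 | trimethylsilyl ester of the rearranged acid, (E)-propenyl on C-5 (not isolated) | C[Si](C)(C)OC(=O)[C@H]([C@@H](/C=C/C)C(=C)COCc1ccc(OC)cc1)[C@@](C)(O[Si](CC)(CC)CC)CCC=C(C)C | intermediate
16 | open-chain primary alcohol: C-2 CH2OH on C-1; C-1 carries the C-10 carbinol carbon (methyl, OSiEt3, 4-methylpent-3-enyl) and C-5; C-5 carries (E)-prop-1-enyl and the 3-(4-methoxybenzyloxy)prop-1-en-2-yl group; C-1, C-5, C-10 as in the target | OC[C@H]([C@@H](/C=C/C)C(=C)COCc1ccc(OC)cc1)[C@@](C)(O[Si](CC)(CC)CC)CCC=C(C)C | intermediate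
17 | bis(9-borabicyclo[3.3.1]nonan-9-yl) derivative of 16, B–O at the C-2 oxygen and B–C at C-3 (not isolated) | B1(OC[C@H]([C@@H](/C=C/C)C(CB2C3CCCC2CCC3)COCc4ccc(OC)cc4)[C@@](C)(O[Si](CC)(CC)CC)CCC=C(C)C)C5CCCC1CCC5 | intermediate
18 | diol: as 16 with C-4 now CH bearing CH2OH (C-3) and CH2O-(4-methoxybenzyl) (C-15); C-4 epimers | OC[C@H]([C@@H](/C=C/C)C(CO)COCc1ccc(OC)cc1)[C@@](C)(O[Si](CC)(CC)CC)CCC=C(C)C | intermediate
19 | 2,3-di-O-benzyl ether of 18 | C(c1ccccc1)OC[C@H]([C@@H](/C=C/C)C(COCc2ccccc2)COCc3ccc(OC)cc3)[C@@](C)(O[Si](CC)(CC)CC)CCC=C(C)C | intermediate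
20 | cyclohept-6-ene: C-1 CH2OBn and C-5 side chain cis, C-10 OSiEt3 cis to both, C-10 methyl trans | C(c1ccccc1)OC[C@@H]2[C@H](C(COCc3ccccc3)COCc4ccc(OC)cc4)C=CCC[C@]2(C)O[Si](CC)(CC)CC | intermediate
21 | cis-fused 2,2-dichlorocyclobutanone on the face anti to the C-5 side chain, C=O (C-13) on C-6, CCl2 (C-11) on C-7 | C(c1ccccc1)OC[C@@H]2[C@H](C(COCc3ccccc3)COCc4ccc(OC)cc4)[C@H]5C(=O)C(Cl)(Cl)[C@H]5CC[C@]2(C)O[Si](CC)(CC)CC | intermediate
22 | endo-2-chlorocyclobutanone (Cl on C-11 cis to C-5 and C-8) | C(c1ccccc1)OC[C@@H]2[C@H](C(COCc3ccccc3)COCc4ccc(OC)cc4)[C@H]5C(=O)[C@@H](Cl)[C@H]5CC[C@]2(C)O[Si](CC)(CC)CC | intermediate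
23 | open hydroxy ketone, C-15 OH free (not isolated) | C(c1ccccc1)OC[C@@H]2[C@H](C(COCc3ccccc3)CO)[C@H]5C(=O)[C@@H](Cl)[C@H]5CC[C@]2(C)O[Si](CC)(CC)CC | intermediate
24 | six-membered hemiketal: ring O, C-13(OH), C-6, C-5, C-4, C-15, fused to the chlorocyclobutane | C(c1ccccc1)OC[C@@H]2[C@H](C(COCc3ccccc3)CO4)[C@H]5[C@]4(O)[C@@H](Cl)[C@H]5CC[C@]2(C)O[Si](CC)(CC)CC | intermediate
25 | seven-membered lactone (C-11, C-13(=O), O, C-15, C-4, C-5, C-6) fused to the C-6/C-7/C-11 cyclopropane, H-11 exo | C(c1ccccc1)OC[C@@H]2[C@@H]3C(COCc4ccccc4)COC(=O)[C@@H]5[C@H]3[C@@H]5CC[C@]2(C)O[Si](CC)(CC)CC | intermediate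
26 | 11-(hydroxymethyl) lactone, CH2OH (C-12) exo | C(c1ccccc1)OC[C@@H]2[C@@H]3C(COCc4ccccc4)COC(=O)[C@]5(CO)[C@H]3[C@@H]5CC[C@]2(C)O[Si](CC)(CC)CC | intermediate
27 | lactol at C-13 (anomers) | C(c1ccccc1)OC[C@@H]2[C@@H]3C(COCc4ccccc4)COC(O)[C@]5(CO)[C@H]3[C@@H]5CC[C@]2(C)O[Si](CC)(CC)CC | intermediate
28 | oxepane with free C-12 hydroxyl | C(c1ccccc1)OC[C@@H]2[C@@H]3C(COCc4ccccc4)COC[C@]5(CO)[C@H]3[C@@H]5CC[C@]2(C)O[Si](CC)(CC)CC | intermediate
29 | C-12 acetate of 28 | C(c1ccccc1)OC[C@@H]2[C@@H]3C(COCc4ccccc4)COC[C@]5(COC(C)=O)[C@H]3[C@@H]5CC[C@]2(C)O[Si](CC)(CC)CC | intermediate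
30 | 2,3-diol, 10-OSiEt3, 12-OAc | OC[C@@H]1[C@@H]2C(CO)COC[C@]3(COC(C)=O)[C@H]2[C@@H]3CC[C@]1(C)O[Si](CC)(CC)CC | intermediate
31 | 2,3-dialdehyde, 10-OSiEt3, 12-OAc | O=C[C@@H]1[C@@H]2C(C=O)COC[C@]3(COC(C)=O)[C@H]2[C@@H]3CC[C@]1(C)O[Si](CC)(CC)CC | intermediate
32 | 2-hydroxy-3,4-dihydro-2H-pyran (enol hemiacetal, anomers; not isolated) | CC(=O)OC[C@@]12COCC3=COC(O)[C@@H]4[C@H]3[C@@H]1[C@@H]2CC[C@]4(C)O[Si](CC)(CC)CC | intermediate
33 | 10-O-triethylsilyl ether of the target | CC(=O)OC[C@@]12COCC3=CO[C@H](OC(C)=O)[C@@H]4[C@H]3[C@@H]1[C@@H]2CC[C@]4(C)O[Si](CC)(CC)CC | intermediate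
34 | CNP0250836.3 | CC(=O)OC[C@@]12COCC3=CO[C@H](OC(C)=O)[C@@H]4[C@H]3[C@@H]1[C@@H]2CC[C@]4(C)O | target

**Step count.** Total steps: 24. Longest linear sequence: 21 steps (steps 1–4, then 8–24).

**Steps most likely to fail**

Step 16. The ring-opened hydroxy ketone may enolise and lose the endo chloride configuration, or the alkoxide adduct may cleave the C-13–C-11 bond instead of undergoing the 1,2-shift. The fallback sets out from 22 and separates ring contraction from lactone formation. External methoxide (NaOMe, MeOH, 0 °C) should contract the four-membered ring with the same inversion at C-11 to give endo methyl ester F1. DDQ then frees the C-15 hydroxyl to give hydroxy ester F2. Transesterification (Ti(OiPr)4 cat., toluene, reflux, removal of methanol) closes the lactone and the route is rejoined at 25.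

Step 9. Chelation by the β-silyloxy group may erode the enolate geometry, or the silyloxide may be lost by β-elimination, giving the wrong C-1/C-5 relationship. The fallback sets out from 9 and switches both the alkene geometry and the enolate geometry. Sonogashira coupling of 9 with commercial (S)-but-3-yn-2-ol gives (S)-enyne F3. Trans-reduction of the propargylic alcohol with NaAlH2(OCH2CH2OMe)2 gives (2S,3E)-dienol F4, and esterification with 7 gives ester F5. Enolisation with LiN(iPr)2 in THF–DMPU and silylation gives ketene acetal F6 with the C-10 carbon cis to the silyloxy oxygen. The chair rearrangement of this (S),(E) combination should lead to the same silyl ester 15, and LiAlH4 reduction rejoins the route at 16.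

Step 23. Enolisation and ring closure may be incomplete, and the kinetic acylation may give poor control of the C-2 configuration. The fallback sets out from 31 and fixes the acetal carbon under thermodynamic control before the acetate is introduced. Acid-catalysed methanolysis (PPTS, MeOH, HC(OMe)3, warm) should give the cyclic enol methyl acetal F7. Acetolysis (Ac2O, cat. Me3SiOTf, CH2Cl2, −40 °C) through the ring oxocarbenium ion, with axial attack of acetate, then rejoins the route at 33.

**Further compounds**

F1 | step 16 | endo methyl cyclopropanecarboxylate (C-13 ester on C-11, C-15 O-(4-methoxybenzyl) retained) | C(c1ccccc1)OC[C@@H]2[C@H](C(COCc3ccccc3)COCc4ccc(OC)cc4)[C@H]5[C@@H](C(=O)OC)[C@H]5CC[C@]2(C)O[Si](CC)(CC)CC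
F2 | step 16 | hydroxy ester (C-15 OH free) | C(c1ccccc1)OC[C@@H]2[C@H](C(COCc3ccccc3)CO)[C@H]5[C@@H](C(=O)OC)[C@H]5CC[C@]2(C)O[Si](CC)(CC)CC
F3 | step 9 | (S)-5-[(4-methoxybenzyloxy)methyl]hex-5-en-3-yn-2-ol | C[C@H](O)C#CC(=C)COCc1ccc(OC)cc1
F4 | step 9 | (2S,3E)-5-[(4-methoxybenzyloxy)methyl]hexa-3,5-dien-2-ol | C[C@H](O)/C=C/C(=C)COCc1ccc(OC)cc1
F5 | step 9 | (2S,3E)-5-[(4-methoxybenzyloxy)methyl]hexa-3,5-dien-2-yl (S)-3,7-dimethyl-3-(triethylsilyloxy)oct-6-enoate | CC(C)=CCC[C@](C)(O[Si](CC)(CC)CC)CC(=O)O[C@@H](C)/C=C/C(=C)COCc1ccc(OC)cc1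
F6 | step 9 | trimethylsilyl ketene acetal of F5, C-10 carbon cis to the silyloxy oxygen | CC(C)=CCC[C@](C)(O[Si](CC)(CC)CC)/C=C(\O[Si](C)(C)C)O[C@@H](C)/C=C/C(=C)COCc1ccc(OC)cc1
F7 | step 23 | cyclic enol methyl acetal (2-methoxy-3,4-dihydro-2H-pyran), 10-OSiEt3, 12-OAc | CC(=O)OC[C@@]12COCC3=COC(OC)[C@@H]4[C@H]3[C@@H]1[C@@H]2CC[C@]4(C)O[Si](CC)(CC)CC
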